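**Assumptions (one line each)**
- The target has no stereocentres (achiral), so "single enantiomer" needs no stereocontrol.
- I read the acyl chain as 32 carbons including the carbonyl (dotriacontanoyl; target C40H72O3), and treat dotriacontanoic acid (lacceroic acid, CAS 3625-52-3) as a catalogue compound.

**Retrosynthetic overview**
- One disconnection: the ester C–O bond, giving tyrosol and dotriacontanoic acid.
- No rings are formed; the benzene ring is bought in tyrosol.
- The only selectivity issue is primary alcohol versus phenol, handled by a chemoselective Mitsunobu esterification with no protecting groups.

**Route**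

Step 1
Reactants: 1, tyrosol [2-(4-hydroxyphenyl)ethanol, 1.2 equiv]; 2, dotriacontanoic acid (n-C31H63CO2H, 1.0 equiv)
Product: 3, Basalethanolide A [2-(4-hydroxyphenyl)ethyl dotriacontanoate]
Conditions: PPh3 (1.2 equiv), DIAD (1.2 equiv, added last, dropwise), THF (about 0.05 M, pre-warmed to dissolve 2), 25 → 40 °C, 12 h; silica chromatography (hexane/EtOAc), then recrystallisation from acetone.
Reagents that add atoms: none (all product atoms come from 1 and 2; PPh3 and DIAD leave as Ph3P=O and the hydrazine dicarboxylate).
Why: In this Mitsunobu esterification the PPh3/DIAD betaine is protonated by the carboxylic acid (pKa about 5) rather than the phenol (pKa about 10), only the aliphatic CH2OH is activated as an alkoxyphosphonium, and the carboxylate displaces Ph3P=O by SN2 at the primary carbon, so the ester forms at the alkyl oxygen while the free phenol is untouched and no stereocentre is created.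

Atom balance: C8H10O2 (1) + C32H64O2 (2) → C40H72O3 (3) + H2O (the tyrosol alkyl oxygen leaves as Ph3P=O; both ester oxygens come from 2).

**Compound list**
1 | Tyrosol, 2-(4-hydroxyphenyl)ethanol | OCCc1ccc(O)cc1 | starting material
2 | Dotriacontanoic acid (lacceroic acid) | CCCCCCCCCCCCCCCCCCCCCCCCCCCCCCCC(=O)O | starting material
3 | Basalethanolide A, 2-(4-hydroxyphenyl)ethyl dotriacontanoate | CCCCCCCCCCCCCCCCCCCCCCCCCCCCCCCC(=O)OCCc1ccc(O)cc1 | target

**Totals**
Total step count: 1. Longest linear sequence: 1.

**Most likely failures and fallbacks**
The route has only one step, so these are its three most likely failure modes.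

1. Loss of chemoselectivity (phenol O-alkylation to aryl ethers or oligomers once the acid is consumed, or phenolic ester formation).
   Fallback: a protecting-group route. Convert 2 to dotriacontanoyl chloride with (COCl)2 and cat. DMF, acylate commercial 2-(4-benzyloxyphenyl)ethanol (pyridine, DMAP, warm CH2Cl2/toluene), then remove the benzyl group with H2, Pd/C in THF/EtOAc. This is 3 steps.

2. Poor solubility or slow reaction of the waxy C32 acid at 40 °C or below, leaving the Mitsunobu incomplete.
   Fallback: a high-temperature catalytic esterification. Use immobilised Candida antarctica lipase B (Novozym 435) in toluene or 2-methyl-2-butanol at 70–80 °C with 4 Å sieves, which acylates only the primary aliphatic OH. Alternatively use Fischer esterification (cat. TsOH, toluene, Dean–Stark, excess tyrosol), under which phenols do not esterify.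

3. Supply or purity of acid 2 (expensive, often contaminated with C30/C34 homologues), or difficult separation of the waxy product from Ph3P=O.
   Fallback: build the acid by chain assembly. Couple docosylmagnesium bromide (from 1-bromodocosane) with 10-bromodecanoic acid (as its magnesium carboxylate) using cat. Li2CuCl4 in THF (C22 + C10 = C32). Recrystallise the acid, then esterify by the phosphine-free lipase method above.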